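# Total synthesis proposal for HY-N2634 (compound 18)

## Analysis of the target

Compound 18 is a single six-membered carbocycle. It is a cyclohexene whose four sp3 ring carbons all bear oxygen, and one of them also bears an oxygenated methylene branch. The ring is numbered C1 (OAc), C2 (OBz), C3=C4, C5 (OH) and C6 (tertiary OH plus C7H2OBz); with C1 to C6 drawn clockwise, β means towards the viewer and α away from the viewer. In these terms 18 carries 1β-OAc, 2α-OBz, 5α-OH and 6β-OH with C7 on the α face, which is (1S,2R,5S,6R); C1–O/C2–O are trans, C1–O/C6–O cis, C5–O/C6–O trans, and C5–O lies on the same face as C7. The sensitive points are the two allylic C–O bonds at C2 and C5 (ionisation, allylic transposition), the ease with which loss of two oxygen substituents leads to an arene, and three esters next to two free hydroxyls, so that any late basic step invites acyl migration. The carbon skeleton is trivial, a C7 unit with the connectivity of benzoic acid; the difficulty lies in the contiguous array C5–C6–C1–C2 with a fully substituted carbinol in its middle, in its absolute configuration, and in telling five oxygens apart as one acetate, two benzoates and two free hydroxyls. The strategy rests on a hidden symmetry: once the oxygens at C1, C2 and C5 are removed and the unsaturation is redistributed, C6 sits on the mirror plane of a cyclohexa-2,5-diene between two enantiotopic alkenes, C5=C4 and C1=C2. Because C5–O is cis to C7, a one-carbon carbonate bridge grown from C7–OH can deliver exactly this oxygen, and the choice of alkene fixes C6 and C5, from which C1 and C2 are then relayed.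

## Retrosynthetic reasoning

**18 ⇒ 17 ⇒ 16.** Only heteroatom bonds are cut here.
- The free C5–OH of 18 is traced back to the silyl ether 17. This hydroxyl sits close to migratable esters and should appear only in a final, non-basic step.
- The acetyl–oxygen bond at C1 is cut next and gives 16. There C1–OH is the only hydroxyl that can be acylated under mild conditions, since C6–OH is tertiary.
- The gain is that C1 never needs a protecting group.

**16 ⇒ 15 + 1.** The C2–O bond is cut.
- It is both allylic and trans to its oxygenated neighbour. It is therefore the natural outcome of an anti opening of the 1β,2β-epoxide 15 by benzoic acid 1.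
- Cutting C1–O instead would demand attack at the hindered carbon next to C6 and would put the benzoate at the wrong position.
- The gain is double. The nucleophile is the very ester that the target needs, and its entry uncovers C1–OH for the acetate.
- The forward reaction must attack C2, not C1 or C4, and must do so with clean inversion.

**15 ⇒ 14.** Both C–O bonds of the oxirane are cut, which leads to the conjugated diene 14.
- The epoxide oxygen and C6–OH are both β, so the tertiary hydroxyl can steer a metal-bound peroxide to the neighbouring C1=C2 alkene.
- For this it must be the only free hydroxyl, hence the silyl ether at C5 and the benzoate at C7.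
- The forward step has to choose one alkene of the diene and one of its faces.

**14 ⇒ 13 ⇒ 12 ⇒ 11.** The O–Si bond at C5, the O–acyl bond at C7 and the two O–C(=O) bonds of the cyclic carbonate 11 are cut in turn.
- Triol 12 holds one primary, one secondary and one tertiary hydroxyl, so the three are told apart by steric class alone.
- The primary one takes the benzoate (13) and the secondary one the silyl group (14). The tertiary one stays free as the directing group.
- No C–O bond to the ring is touched, so C5 and C6 keep their configuration.

**11 ⇒ 10.** The C3=C4 alkene is traced back to a C4–I bond and a C3–H bond. In the cis-fused iodocarbonate 10 the β-iodide has an antiperiplanar hydrogen only on C3, since C5–H is also β. An amidine base can therefore form only the alkene that the target needs. The halogen that served to set stereochemistry thus also becomes the leaving group that installs the unsaturation.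

**10 ⇒ 6 + 7 + 8 (through 9).** Three bonds are cut: C5–O, C4–I and the bond between the C7 oxygen and the carbonate carbon.
- This returns the achiral diene diol 6, carbon dioxide 7 and N-iodosuccinimide 8.
- The cut is made from C7–O and not from C6–O. A bridge from the tertiary oxygen would place the new oxygen cis to C6–O, which is the wrong diastereomer.
- The gain is large: one ring and three stereocentres from a flat, symmetric precursor and a one-carbon gas.
- The forward reaction must let the hemicarbonate 9, not the free alcohol, act as nucleophile. Above all it must pick one of two enantiotopic alkenes.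

**6 ⇒ 5 ⇒ 3 (through 4) ⇒ 2 ⇒ 1.**
- The C7 carbinol is traced to the ester 5.
- The C6–O bond is traced to an electrophilic oxygen transfer onto the cross-conjugated dienolate 4 of ester 3.
- The skipped diene is traced to the dissolving-metal reduction of benzoic acid 1 by way of acid 2.
- All seven carbons of the core thus come from 1. The chemistry before the key step is routine, so the risk of the route sits in the desymmetrisation.

## Alternatives that were turned down

Alternative 1: The ring bond C5–C6 is cut by a retro-[3,3] shift, so that the carbocycle unfolds to a six-membered sugar lactone (Ireland–Claisen ring contraction).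
- **Forward key step.** D-Glucono-1,5-lactone A1 would be triethylsilylated at its three secondary hydroxyls, and its primary carbinol would be turned into an E-alkenyl pinacolboronate, giving lactone A2. Enolisation and O-silylation give ketene acetal A3. This rearranges to acid A4, which makes C5–C6, breaks the lactone C3–O bond and creates C3=C4 and the ring in one event.
- **For it.**
  - Sugar carbons 3 and 4 become C1 and C2 with the correct trans relation and the correct absolute configuration.
  - The two-carbon bridge C1–C2 between the reacting termini allows only a boat transition state. From it the E-alkene places boron cis to C7 and the C6 oxygen cis to C1–O, as 18 requires.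
  - Boron is later exchanged for oxygen with retention.
  - On the source of absolute configuration and on the predictability of the key step this plan is stronger than the chosen one.
- **Against it.**
  - Enolising A2 places an enolate next to a β-silyloxy group, the classical setting for β-elimination in aldonolactones.
  - A4 is an allylic boronate, open to 1,3-boron shift and protodeboronation before it is oxidised.
  - The carboxyl group still has to be reduced to C7H2OH.
  - The oxygens at C1, C2 and C6 emerge under three identical silyl groups. The acetate/benzoate distinction between two neighbouring secondary positions must therefore be built by extra protecting-group steps.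
- **Comparison.** With the selective manipulations between A1 and A2, the sequence should exceed thirteen steps. In exchange, the chosen strategy offers a ring that is bought ready-made and an acyl pattern that follows from mechanism.

Alternative 2: No bond of the final skeleton is cut. Instead C3=C4 is masked by two temporary C–C bonds to a five-carbon diene, and the ring is traced back to a quinone.
- **Forward key step.** 2-(Benzoyloxymethyl)-1,4-benzoquinone A5 and cyclopentadiene A6 would combine in a catalytic enantioselective endo Diels–Alder reaction at the unsubstituted quinone alkene. The product is tricycle A7, whose folded shape leaves only the convex face open.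
- **For it.**
  - A convex-face cis-dihydroxylation of C6=C1 and convex-face hydride delivery to the C2 and C5 carbonyls would give the β,β/α,α oxygen pattern of 18.
  - Every reaction type involved is established. In reliability this plan is clearly stronger than step 5 of the chosen route.
- **Against it.**
  - After reduction, C2–OH and C5–OH are two secondary alcohols in almost the same concave environment, yet one must become a benzoate and the other stay free. C1–OH is a third competitor, so the reductions and acylations have to be staged one by one.
  - A7 has acidic ring-fusion hydrogens and a benzoate in a vinylogous β-position. Tautomerisation to an aromatic ring and loss of benzoate both threaten.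
  - The C6=C1 alkene is electron-poor and slow towards electrophilic oxidants.
  - The cycloreversion needs strong heating late in the route. At that stage the molecule carries allylic esters, a tertiary alcohol and mobile acyl groups.
  - Five carbons are carried along and then thrown away.
- **Comparison.** The chosen strategy is riskier in one step but uses no masking. The iodide that records the stereochemical decision is also the leaving group that makes C3=C4, and no thermal step is needed.

Alternative 3: The C1–C6 bond is cut. This opens the ring to the acyclic Z-configured keto-aldehyde A8, with p-methoxybenzyl ethers at the C2 and C7 oxygens and a silyl ether at C5.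
- **Forward key step.** A divalent samarium reductant would couple aldehyde C1 with ketone C6 (pinacol cyclisation) to give the cis-diol A9.
- **For it.**
  - The fully substituted carbinol and C1 arise in a single C–C bond formation.
  - Metal-bridged ketyl coupling favours cis-diols placed anti to flanking alkoxy groups. Here both C2–O and C5–O are trans to the new hydroxyls, so substrate control is matched.
  - The protecting groups map onto the target. C1–OH is free for the acetate, the benzyl-type ethers sit where the two benzoates go, and the silyl ether sits where the free hydroxyl goes.
  - Its endgame would be shorter than steps 7 to 13 of the chosen route, and on this point it is stronger.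
- **Against it.**
  - Both carbonyls carry α-oxygen substituents (C2, C5, C7), two of them allylic as well. Reductive cleavage of α-C–O bonds is a standard reaction of the same reductant.
  - A8 is an α-alkoxy-β,γ-unsaturated carbonyl compound at both ends. It is prone to epimerisation and to migration of the Z-alkene into conjugation.
  - A8 has to be assembled with two stereocentres in a 1,4-relation across the alkene, defined alkene geometry and differentiated termini. That means a long linear prelude.
- **Comparison.** The chosen strategy buys the ring, reaches its key substrate in four routine steps and sets the absolute configuration catalytically.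

Key step: step 5

Assumption: the sense of induction of the chiral bis(amidine) salt on this new substrate class cannot be derived from first principles. Both catalyst enantiomers are equally accessible, and the one that selects the alkene leading to 10 is assigned by a test reaction.

## Route

Step 1
Reactants: 1 benzoic acid
Product: 2 cyclohexa-2,5-diene-1-carboxylic acid
Conditions: Na, NH3 (l), EtOH, −78 to −33 °C; NH4Cl; aq. HCl to pH 3, 0 °C
Reagents that add atoms: none
Why: Birch reduction; the carboxylate directs protonation to the ipso and para carbons, so the 1,4-dihydro acid with the skipped diene is the regular product, and no stereocentre is formed.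

Step 2
Reactants: 2 cyclohexa-2,5-diene-1-carboxylic acid
Product: 3 methyl cyclohexa-2,5-diene-1-carboxylate
Conditions: MeOH, H2SO4 (cat.), reflux
Reagents that add atoms: methanol CO
Why: Fischer esterification; catalytic acid in methanol does not protonate the isolated alkenes, and the ester allows a clean mono-anionic enolate in the next step.

Step 3
Reactants: 3 methyl cyclohexa-2,5-diene-1-carboxylate
Product: 5 methyl 1-hydroxycyclohexa-2,5-diene-1-carboxylate, via potassium dienolate 4 (not isolated)
Conditions: KN(SiMe3)2, THF, −78 °C; 3-phenyl-2-(phenylsulfonyl)oxaziridine, −78 °C; AcOH (1 equiv) quench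
Reagents that add atoms: 3-phenyl-2-(phenylsulfonyl)oxaziridine O=S(=O)(c1ccccc1)N1OC1c1ccccc1
Why: Enolate hydroxylation with an N-sulfonyloxaziridine (Davis oxidation); the cross-conjugated dienolate 4 takes up electrophiles at its central α-carbon, as in Birch reduction–alkylation, so the skipped diene is kept. Product 5 is achiral (mirror plane through C6, C3 and C7), and the potassium counter-ion limits addition of the enolate to the sulfonimine by-product.

Step 4
Reactants: 5 methyl 1-hydroxycyclohexa-2,5-diene-1-carboxylate
Product: 6 1-(hydroxymethyl)cyclohexa-2,5-dien-1-ol
Conditions: LiAlH4, Et2O, 0 °C; H2O/aq. NaOH work-up; base-washed glassware, used at once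
Reagents that add atoms: none
Why: Ester reduction with LiAlH4, to which isolated alkenes are inert. The alkaline work-up keeps the bis-allylic tertiary alcohol away from acid, which would ionise C6–OH and drive aromatisation.

Step 5
Reactants: 6 1-(hydroxymethyl)cyclohexa-2,5-dien-1-ol; 7 carbon dioxide; 8 N-iodosuccinimide
Product: 10 (4aR,8R,8aR)-4a-hydroxy-8-iodo-4a,7,8,8a-tetrahydro-4H-1,3-benzodioxin-2-one (route numbering: 4β-I 5α-O 6β-OH with C1=C2), via alkyl hydrogen carbonate 9 (not isolated)
Conditions: CO2 (1 atm), NIS (1.05 equiv), threo-N,N′-bis[4-(pyrrolidin-1-yl)quinolin-2-yl]-1,2-diphenylethane-1,2-diamine·HNTf2 (10 mol %, the enantiomer that gives the (4aR,8R,8aR) product), 4 Å molecular sieves, toluene, −20 °C, dark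
Reagents that add atoms: carbon dioxide O=C=O; N-iodosuccinimide O=C1CCC(=O)N1I
Why: Proposed new method: the primary C7–OH of 6 adds reversibly to CO2 and the free amidine of the half-protonated catalyst holds the resulting alkyl hydrogen carbonate 9 as a hydrogen-bonded ion pair, while the amidinium N–H activates 8 through a succinimide carbonyl. Iodine is passed to the β face of one ring alkene and the carbonate oxygen opens the iodonium ion at C5 from the α face, which closes the 1,3-dioxan-2-one ring in a 6-exo mode (C4 stays outside the new ring) and releases succinimide. The closest known reaction types are the enantioselective iodocarbonation of acyclic homoallylic alcohols with CO2 under chiral Brønsted acid–base catalysis and the catalytic desymmetrising halolactonisation of cyclohexa-2,5-diene-1-carboxylic acids; a CO2-derived nucleophile has not been used to choose between two enantiotopic ring alkenes. C6 becomes stereogenic only through the choice between C5=C4 and C1=C2, and this choice, the one selectivity that the substrate cannot supply, must come from the chiral pocket, helped by C6–OH as an extra hydrogen-bond anchor. C5 is controlled by the tether: the O–C(=O)–O arm reaches C5 only on the face that carries C7, hence the cis ring fusion and the 5α oxygen. C4 is controlled by the anti mechanism of iodonium opening, which places iodine β and trans-diaxial to C5–O. Attack at C5 and not at C4 follows from the tether length (C4 would need a bridged seven-membered ring), and the primary hydroxyl is carbonated in preference to the hindered tertiary one, whose five-ring closure would in any case need the iodonium ion on the other face. One equivalent of 8 leaves C1=C2 intact, and the buffered amidinium salt, the sieves and the low temperature are chosen to keep 6 from ionising at C6.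

Step 6
Reactants: 10 iodocarbonate
Product: 11 (4aR,8aS)-4a-hydroxy-4a,8a-dihydro-4H-1,3-benzodioxin-2-one (conjugated C1=C2–C3=C4 diene with 5α,7-cyclic carbonate and 6β-OH)
Conditions: DBU (2 equiv), toluene, 0 °C to rt
Reagents that add atoms: none
Why: E2 elimination; the axial 4β-iodide has an antiperiplanar hydrogen only on C3 (C5–H is β and syn to iodine), and that hydrogen is also allylic, so C3=C4 should form quickly and exclusively. C5 and C6 are not touched.

Step 7
Reactants: 11 diene carbonate
Product: 12 (1R,6S)-1-(hydroxymethyl)cyclohexa-2,4-diene-1,6-diol (5α-OH 6β-OH in route numbering)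
Conditions: K2CO3 (0.2 equiv), MeOH, 0 °C; filtration through a short silica pad (1% Et3N)
Reagents that add atoms: none
Why: Base-catalysed transesterification of a strained six-membered cyclic carbonate; only acyl–oxygen bonds break, so C5 and C6 keep their configuration. The basic medium suits this acid-labile dihydrodiol-type triene-free triol.

Step 8
Reactants: 12 triol
Product: 13 [(1R,6S)-1,6-dihydroxycyclohexa-2,4-dien-1-yl]methyl benzoate
Conditions: BzCl (1.05 equiv), pyridine, CH2Cl2, −40 °C
Reagents that add atoms: benzoyl chloride O=C(Cl)c1ccccc1
Why: Rate-selective acylation (primary before secondary before tertiary hydroxyl) at low temperature with one equivalent of acyl chloride. A primary ester is also the thermodynamic resting place should any 1,3-acyl shift between C5–O and C7–O occur.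

Step 9
Reactants: 13 C7 benzoate
Product: 14 [(1R,6S)-6-(tert-butyldimethylsilyloxy)-1-hydroxycyclohexa-2,4-dien-1-yl]methyl benzoate
Conditions: TBSOTf (1.1 equiv), 2,6-lutidine, CH2Cl2, −78 °C
Reagents that add atoms: tert-butyldimethylsilyl trifluoromethanesulfonate CC(C)(C)[Si](C)(C)OS(=O)(=O)C(F)(F)F
Why: Silyl ether formation; at −78 °C with one equivalent the secondary C5–OH reacts well before the tertiary C6–OH, and the lutidine buffer protects the acid-sensitive diene. C6–OH is left as the only free hydroxyl.

Step 10
Reactants: 14 silyl ether
Product: 15 [5α-(tert-butyldimethylsilyloxy)-1β,2β-epoxy-6β-hydroxycyclohex-3-en-6-yl]methyl benzoate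
Conditions: VO(acac)2 (5 mol %), tBuOOH (decane, 1.3 equiv), CH2Cl2, 0 °C
Reagents that add atoms: tert-butyl hydroperoxide CC(C)(C)OO
Why: Vanadium-catalysed hydroxyl-directed epoxidation of an allylic alcohol; the pentavalent vanadium alkoxide formed at C6–OH carries the peroxide to the adjacent C1=C2 alkene on the β face, which sets C1 and, for the time being, C2. C3=C4 is only homoallylic to this hydroxyl, and the neutral by-product spares the vinyl epoxide.

Step 11
Reactants: 15 vinyl epoxide; 1 benzoic acid
Product: 16 [2α-benzoyloxy-5α-(tert-butyldimethylsilyloxy)-1β,6β-dihydroxycyclohex-3-en-6-yl]methyl benzoate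
Conditions: PhCO2H (2 equiv), Ti(OiPr)4 (1.5 equiv), CH2Cl2, 0 °C to rt; aq. tartaric acid work-up
Reagents that add atoms: benzoic acid OC(=O)c1ccccc1
Why: Ti(OiPr)4-mediated opening of a 2,3-epoxy alcohol by a carboxylic acid (Caron–Sharpless opening); titanium bridges C6–O and the syn epoxide oxygen and directs the nucleophile to the distal carbon C2, which is also the allylic and thus activated position. SN2 inversion puts the benzoate α and leaves C1–OH β, while the 5α-silyloxy group shields C4 against conjugate attack.

Step 12
Reactants: 16 hydroxy benzoate
Product: 17 [1β-acetoxy-2α-benzoyloxy-5α-(tert-butyldimethylsilyloxy)-6β-hydroxycyclohex-3-en-6-yl]methyl benzoate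
Conditions: Ac2O (1.5 equiv), pyridine, 4-(dimethylamino)pyridine (0.1 equiv), CH2Cl2, 0 °C to rt
Reagents that add atoms: acetic anhydride CC(=O)OC(C)=O
Why: Nucleophile-catalysed acetylation; the secondary C1–OH is the only hydroxyl that reacts under these conditions, since the tertiary C6–OH needs forcing. No stereocentre is affected.

Step 13
Reactants: 17 silyl ether
Product: 18 HY-N2634 [(1R,2S,5R,6S)-6-acetoxy-5-benzoyloxy-1,2-dihydroxycyclohex-3-en-1-yl]methyl benzoate
Conditions: HF·pyridine, pyridine/THF, 0 °C to rt (plastic vessel)
Reagents that add atoms: none
Why: Fluoride-induced silyl ether cleavage in a weakly acidic medium; no alkoxide is formed, so acyl migration towards C5–OH or C6–OH is suppressed and the allylic esters survive. The Si–O bond breaks, so C5 keeps its configuration.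

## Compound list

1 | benzoic acid | OC(=O)c1ccccc1 | starting material
2 | cyclohexa-2,5-diene-1-carboxylic acid | OC(=O)C1C=CCC=C1 | intermediate
3 | methyl cyclohexa-2,5-diene-1-carboxylate | COC(=O)C1C=CCC=C1 | intermediate
4 | potassium dienolate of 3 (not isolated) | COC([O-])=C1C=CCC=C1.[K+] | intermediate
5 | methyl 1-hydroxycyclohexa-2,5-diene-1-carboxylate | COC(=O)C1(O)C=CCC=C1 | intermediate
6 | 1-(hydroxymethyl)cyclohexa-2,5-dien-1-ol | OCC1(O)C=CCC=C1 | intermediate
7 | carbon dioxide | O=C=O | starting material
8 | N-iodosuccinimide | O=C1CCC(=O)N1I | starting material
9 | (1-hydroxycyclohexa-2,5-dien-1-yl)methyl hydrogen carbonate (not isolated) | OC(=O)OCC1(O)C=CCC=C1 | intermediate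
10 | (4aR,8R,8aR)-4a-hydroxy-8-iodo-4a,7,8,8a-tetrahydro-4H-1,3-benzodioxin-2-one; cis-fused 5α,7-carbonate, 4β-iodide, 6β-OH, C1=C2 | C1=CC[C@@H](I)[C@H]3[C@]1(O)COC(=O)O3 | intermediate
11 | (4aR,8aS)-4a-hydroxy-4a,8a-dihydro-4H-1,3-benzodioxin-2-one; 5α,7-carbonate, 6β-OH, C1=C2–C3=C4 | C1=CC=C[C@H]3[C@]1(O)COC(=O)O3 | intermediate
12 | (1R,6S)-1-(hydroxymethyl)cyclohexa-2,4-diene-1,6-diol | C1=CC=C[C@H](O)[C@]1(O)CO | intermediate
13 | [(1R,6S)-1,6-dihydroxycyclohexa-2,4-dien-1-yl]methyl benzoate | C1=CC=C[C@H](O)[C@]1(O)COC(=O)c1ccccc1 | intermediate
14 | [(1R,6S)-6-(tert-butyldimethylsilyloxy)-1-hydroxycyclohexa-2,4-dien-1-yl]methyl benzoate | C1=CC=C[C@H](O[Si](C)(C)C(C)(C)C)[C@]1(O)COC(=O)c1ccccc1 | intermediate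
15 | 1β,2β-epoxide of 14 (5α-OTBS, 6β-OH, C3=C4) | O1[C@H]2[C@@H]1C=C[C@H](O[Si](C)(C)C(C)(C)C)[C@]2(O)COC(=O)c1ccccc1 | intermediate
16 | 1β-OH, 2α-OBz, 5α-OTBS, 6β-OH cyclohex-3-ene with 6α-CH2OBz | O[C@H]1[C@H](OC(=O)c2ccccc2)C=C[C@H](O[Si](C)(C)C(C)(C)C)[C@]1(O)COC(=O)c1ccccc1 | intermediate
17 | 1β-OAc, 2α-OBz, 5α-OTBS, 6β-OH cyclohex-3-ene with 6α-CH2OBz | CC(=O)O[C@H]1[C@H](OC(=O)c2ccccc2)C=C[C@H](O[Si](C)(C)C(C)(C)C)[C@]1(O)COC(=O)c1ccccc1 | intermediate
18 | HY-N2634, [(1R,2S,5R,6S)-6-acetoxy-5-benzoyloxy-1,2-dihydroxycyclohex-3-en-1-yl]methyl benzoate | CC(=O)O[C@H]1[C@H](OC(=O)c2ccccc2)C=C[C@H](O)[C@]1(O)COC(=O)c1ccccc1 | target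

## Step count and least certain steps

Total step count: 13. Longest linear sequence: 13 steps, from 1 to 18. Compounds 7 and 8 are bought, and 1 is used a second time in step 11.

**Step 5 (key step, new method).**
- The most likely failure is weak discrimination between the two enantiotopic alkenes. This catalyst type has been shaped on acyclic 1,1-disubstituted alkenes, where a prochiral face and not an alkene pair is chosen.
- The free C7–OH may also capture the iodonium ion directly at the electronically favoured C4 (a 5-endo etherification that bypasses CO2).
- Acid-triggered loss of water from 6 with aromatisation is a further risk.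
- Fallback with known chemistry, from 6 back to 10:
  - The primary hydroxyl of 6 is converted with di-tert-butyl dicarbonate and 1-methylimidazole into tert-butyl (1-hydroxycyclohexa-2,5-dien-1-yl)methyl carbonate F1. This masks the hydroxyl against etherification.
  - Iodocarbonate cyclisation of this homoallylic tert-butyl carbonate with 8 in toluene over NaHCO3 at low temperature follows the same cis-fused, anti-addition geometry with loss of the tert-butyl group. It gives 10 as a racemate together with the mirror-image iodocarbonate F2.
  - Preparative chromatography on a polysaccharide chiral stationary phase removes F2, and the route is rejoined at 10.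
  - Half of the material is lost, but all later steps stay unchanged.

**Step 3.**
- The electron-rich dienolate may be dehydrogenated by electron transfer to the oxidant, so that the ring aromatises.
- Oxygen transfer at a ring terminus of the pentadienyl system, or addition of the enolate to the sulfonimine, may also compete.
- Fallback, from 3 back to 5:
  - Ester 3 is deprotonated with LiN(iPr)2 and trapped with Me3SiCl as the silyl ketene acetal F3.
  - Rubottom oxidation of this neutral, far more electron-rich alkene with buffered mCPBA (NaHCO3, CH2Cl2/hexane, −20 °C) gives methyl 1-(trimethylsilyloxy)cyclohexa-2,5-diene-1-carboxylate F4.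
  - Et3N·3HF in THF at 0 °C then frees 5.
  - Neither a free enolate nor a free alkoxide ever meets the oxidant.

**Step 6.**
- Under base the carbonate may migrate onto the neighbouring C6–OH, since the five-membered isomer is more stable. This would free the C5 alkoxide, which could displace the trans iodide before E2 elimination takes place.
- Fallback, from 10 back to 11:
  - The iodide is displaced with inversion by PhSeNa (from PhSeSePh and NaBH4, EtOH/THF, 0 °C), a soft and weakly basic nucleophile, to give the 4α-phenylselenide F5.
  - Oxidation with H2O2/pyridine gives the selenoxide F6. Its syn elimination can use only the α-hydrogen at C3, because C5–H is β, and leads to 11.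
  - Any direct elimination during the displacement also ends at 11.

**Step 10.**
- Oxygen transfer to the wrong alkene of the diene or to both, Lewis-acid-induced opening of the vinyl epoxide on the catalyst, and [4+2] dimerisation of the diene on standing are the likely failures.
- Fallback, from 10 back to 15, by changing the order of events so that only one alkene is present during oxidation:
  - VO(acac)2/tBuOOH epoxidation of 10, directed by C6–OH, gives the 1β,2β-epoxy iodocarbonate F7.
  - DBU elimination gives the vinyl epoxide carbonate F8.
  - K2CO3/MeOH at 0 °C gives the epoxy triol F9.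
  - Low-temperature benzoylation gives the epoxy diol C7-benzoate F10.
  - Silylation with TBSOTf/2,6-lutidine rejoins the route at 15.
  - The step count does not change.

**Step 11.**
- Conjugate attack at C4, partial ionisation to an allyl cation with erosion of inversion, competition by isopropoxide as nucleophile, and titanium-promoted ester exchange are the likely failures.
- Fallback, from 14 back to 16, which avoids the vinyl epoxide altogether:
  - Hydrogen-bond-directed dihydroxylation of 14 with OsO4 and N,N,N′,N′-tetramethylethylenediamine (CH2Cl2, −78 °C; aq. Na2SO3 work-up) is steered by C6–OH to the β face of C1=C2. It gives the 1β,2β-cis-diol F11.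
  - A Mitsunobu reaction with 1, PPh3 and diisopropyl azodicarboxylate activates the less hindered allylic C2–OH and inverts it to the 2α-benzoate, which is 16.

## Further compounds

F1 | step 5 | tert-butyl (1-hydroxycyclohexa-2,5-dien-1-yl)methyl carbonate | CC(C)(C)OC(=O)OCC1(O)C=CCC=C1
F2 | step 5 | (4aS,8S,8aS)-4a-hydroxy-8-iodo-4a,7,8,8a-tetrahydro-4H-1,3-benzodioxin-2-one (mirror image of 10) | C1=CC[C@H](I)[C@@H]3[C@@]1(O)COC(=O)O3
F3 | step 3 | [(cyclohexa-2,5-dien-1-ylidene)(methoxy)methoxy]trimethylsilane | COC(O[Si](C)(C)C)=C1C=CCC=C1
F4 | step 3 | methyl 1-(trimethylsilyloxy)cyclohexa-2,5-diene-1-carboxylate | COC(=O)C1(O[Si](C)(C)C)C=CCC=C1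
F5 | step 6 | 4α-phenylselanyl analogue of 10 (5α,7-carbonate, 6β-OH, C1=C2) | C1=CC[C@H]([Se]c2ccccc2)[C@H]3[C@]1(O)COC(=O)O3
F6 | step 6 | selenoxide of F5 | C1=CC[C@H]([Se](=O)c2ccccc2)[C@H]3[C@]1(O)COC(=O)O3
F7 | step 10 | 1β,2β-epoxide of 10 (4β-iodide, 5α,7-carbonate, 6β-OH) | O1[C@H]2[C@@H]1C[C@@H](I)[C@H]3[C@]2(O)COC(=O)O3
F8 | step 10 | 1β,2β-epoxy-cyclohex-3-ene 5α,7-cyclic carbonate with 6β-OH | O1[C@H]2[C@@H]1C=C[C@H]3[C@]2(O)COC(=O)O3
F9 | step 10 | 1β,2β-epoxy-6α-(hydroxymethyl)cyclohex-3-ene-5α,6β-diol | O1[C@H]2[C@@H]1C=C[C@H](O)[C@]2(O)CO
F10 | step 10 | (1β,2β-epoxy-5α,6β-dihydroxycyclohex-3-en-6-yl)methyl benzoate | O1[C@H]2[C@@H]1C=C[C@H](O)[C@]2(O)COC(=O)c1ccccc1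
F11 | step 11 | [5α-(tert-butyldimethylsilyloxy)-1β,2β,6β-trihydroxycyclohex-3-en-6-yl]methyl benzoate | O[C@H]1[C@@H](O)C=C[C@H](O[Si](C)(C)C(C)(C)C)[C@]1(O)COC(=O)c1ccccc1
A1 | alternative 1 | D-glucono-1,5-lactone | OC[C@@H]1[C@@H](O)[C@H](O)[C@@H](O)C(=O)O1
A2 | alternative 1 | 2,3,4-tri-O-triethylsilyl-D-glucono-1,5-lactone with C6 changed into an E-alkenyl pinacolboronate | CC1(C)OB(/C=C/[C@@H]2[C@@H](O[Si](CC)(CC)CC)[C@H](O[Si](CC)(CC)CC)[C@@H](O[Si](CC)(CC)CC)C(=O)O2)OC1(C)C
A3 | alternative 1 | triethylsilyl ketene acetal of A2 | CC1(C)OB(/C=C/[C@@H]2[C@@H](O[Si](CC)(CC)CC)[C@H](O[Si](CC)(CC)CC)C(O[Si](CC)(CC)CC)=C(O[Si](CC)(CC)CC)O2)OC1(C)C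
A4 | alternative 1 | 5-(pinacolboryl)-1,2,6-tris(triethylsilyloxy)cyclohex-3-ene-6-carboxylic acid (target numbering) | CC[Si](CC)(CC)O[C@H]1[C@H](O[Si](CC)(CC)CC)C=C[C@H](B2OC(C)(C)C(C)(C)O2)[C@]1(O[Si](CC)(CC)CC)C(=O)O
A5 | alternative 2 | 2-(benzoyloxymethyl)-1,4-benzoquinone | O=C1C=CC(=O)C(COC(=O)c2ccccc2)=C1
A6 | alternative 2 | cyclopentadiene | C1C=CC=C1
A7 | alternative 2 | endo cyclopentadiene adduct of A5 at the unsubstituted alkene | O=C1C=C(COC(=O)c2ccccc2)C(=O)[C@@H]4[C@H]1[C@@H]3C=C[C@H]4C3
A8 | alternative 3 | Z-configured keto-aldehyde with C2 and C7 p-methoxybenzyl ethers and C5 silyl ether | O=C[C@H](OCc1ccc(OC)cc1)/C=C\[C@H](O[Si](C)(C)C(C)(C)C)C(=O)COCc1ccc(OC)cc1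
A9 | alternative 3 | cyclohexene cis-1,6-diol with protected C2, C5 and C7 oxygens | O[C@H]1[C@H](OCc2ccc(OC)cc2)C=C[C@H](O[Si](C)(C)C(C)(C)C)[C@]1(O)COCc1ccc(OC)cc1
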